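**Assumption:** the SMILES is read as 8R,10R in the side chain, all‑E triene, and the two cyclohexane hydroxyls cis (pyridone trans to the secondary OH); compounds 1, 12, 14 and all reagents are taken as commercial.

**Retrosynthetic overview**
1. Militarinone A ⇐ one fluoride step on a fully silicon‑protected 3‑trienoyl‑2,4‑dialkoxypyridine N‑oxide; the N‑oxide plus 2‑alkoxy group is the masked N‑hydroxy‑2‑pyridone, and the N–O bond is installed before any alkene exists.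
2. C3–acyl bond ⇐ iodine–magnesium exchange on the 3‑iodopyridine N‑oxide and acylation with the intact trienyl Weinreb amide.
3. Key step: the cis‑1,4‑diol ⇐ singlet‑oxygen [4+2] cycloaddition to a 5‑(cyclohexa‑1,3‑dienyl)pyridine (Negishi coupling of the bromopyridine with a dienyl triflate), then hydrogenation; the peroxide bridge fixes the cis relationship.
4. Side chain ⇐ lipase desymmetrisation of a meso diacetate (sets C8 and C10), tosylate–cuprate coupling, Wittig and vinylogous HWE olefinations.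
5. Ring order: pyridine (from 14) and carbocycle (from 12) are bought; the only ring formed is the transient 2,3‑dioxabicyclo[2.2.2]octene (step 12), opened again in step 13.

**Route**

Step 1
Reactants: 1 cis‑2,4‑dimethylglutaric anhydride (meso)
Product: 2 meso‑2,4‑dimethylpentane‑1,5‑diol
Conditions: LiAlH4, THF, 0 °C → reflux
Reagents that add atoms: none
Why: Hydride reduction of the anhydride takes both acyl carbons to CH2OH faster than the α‑centres epimerise, so the meso relationship of the two methyl groups is kept.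

Step 2
Reactants: 2 meso‑2,4‑dimethylpentane‑1,5‑diol
Product: 3 meso‑2,4‑dimethylpentane‑1,5‑diyl diacetate
Conditions: Ac2O, pyridine, DMAP (cat.), CH2Cl2, 23 °C
Reagents that add atoms: acetic anhydride, CC(=O)OC(C)=O
Why: DMAP‑catalysed acylation of both primary alcohols gives the substrate for enzymatic hydrolysis; no stereocentre is touched.

Step 3
Reactants: 3 meso‑2,4‑dimethylpentane‑1,5‑diyl diacetate
Product: 4 (2R,4S)‑5‑hydroxy‑2,4‑dimethylpentyl acetate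
Conditions: Pseudomonas fluorescens lipase (lipase AK), phosphate buffer pH 7, 25 °C
Reagents that add atoms: none
Why: Enzymatic desymmetrisation: the lipase hydrolyses only the acetate on the arm next to the S carbon (the arm it would acylate in diol 2, which would give the enantiomer), so one step fixes the absolute configuration of both methyl‑bearing carbons (future C8 and C10).

Step 4
Reactants: 4 (2R,4S)‑5‑hydroxy‑2,4‑dimethylpentyl acetate
Product: 5 (2R,4S)‑2,4‑dimethyl‑5‑(tosyloxy)pentyl acetate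
Conditions: TsCl, pyridine, CH2Cl2, 0 → 23 °C
Reagents that add atoms: 4‑methylbenzenesulfonyl chloride, Cc1ccc(cc1)S(Cl)(=O)=O
Why: Sulfonylation of the free primary alcohol activates the arm that becomes the ethyl terminus; no stereocentre is touched.

Step 5
Reactants: 5 (2R,4S)‑2,4‑dimethyl‑5‑(tosyloxy)pentyl acetate
Product: 7 (2R,4R)‑2,4‑dimethylhexan‑1‑ol, via (2R,4R)‑2,4‑dimethylhexyl acetate 6 (not isolated)
Conditions: CuI, MeLi (gives Me2CuLi), Et2O, −30 → 0 °C; then K2CO3 (cat.), MeOH, 23 °C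
Reagents that add atoms: lithium dimethylcuprate (made in the flask from MeLi and CuI), [Li+].C[Cu-]C
Why: SN2 coupling of a Gilman cuprate with the primary tosylate turns CH2OTs into ethyl while sparing the acetate at or below 0 °C (the centre is untouched, its descriptor changes from S to R by priority only), and base‑catalysed transesterification then frees the alcohol.

Step 6
Reactants: 7 (2R,4R)‑2,4‑dimethylhexan‑1‑ol
Product: 9 (2E,4R,6R)‑2,4,6‑trimethyloct‑2‑enal, via (2R,4R)‑2,4‑dimethylhexanal 8 (not isolated)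
Conditions: PhI(OAc)2, TEMPO (10 mol %), CH2Cl2, 23 °C; then Ph3P=C(CH3)CHO, toluene, 80 °C
Reagents that add atoms: 2‑(triphenylphosphoranylidene)propanal, CC(C=O)=P(c1ccccc1)(c1ccccc1)c1ccccc1
Why: TEMPO oxidation gives the α‑chiral aldehyde without epimerisation and the stabilised ylide traps it in a Wittig reaction that is E‑selective for the trisubstituted alkene and stops at the less electrophilic enal.

Step 7
Reactants: 9 (2E,4R,6R)‑2,4,6‑trimethyloct‑2‑enal
Product: 10 ethyl (2E,4E,6E,8R,10R)‑6,8,10‑trimethyldodeca‑2,4,6‑trienoate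
Conditions: (EtO)2P(O)CH2CH=CHCO2Et, LiN(SiMe3)2, THF, −78 → 0 °C
Reagents that add atoms: triethyl 4‑phosphonocrotonate, CCOC(=O)/C=C/CP(=O)(OCC)OCC
Why: Vinylogous Horner–Wadsworth–Emmons olefination forms the new 4E alkene under thermodynamic control of the elimination, the 2E bond coming from the reagent.

Step 8
Reactants: 10 ethyl (2E,4E,6E,8R,10R)‑6,8,10‑trimethyldodeca‑2,4,6‑trienoate
Product: 11 (2E,4E,6E,8R,10R)‑N‑methoxy‑N,6,8,10‑tetramethyldodeca‑2,4,6‑trienamide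
Conditions: MeNHOMe·HCl, i‑PrMgCl, THF, −20 °C
Reagents that add atoms: N,O‑dimethylhydroxylamine hydrochloride, CNOC.Cl
Why: Ester aminolysis by the magnesium amide formed in the flask attacks the ester carbonyl directly at low temperature and leaves the triene geometry untouched.

Step 9
Reactants: 12 cyclohex‑2‑en‑1‑one
Product: 13 cyclohexa‑1,3‑dien‑1‑yl trifluoromethanesulfonate
Conditions: Tf2O, 2,6‑di‑tert‑butyl‑4‑methylpyridine, CH2Cl2, 0 → 23 °C
Reagents that add atoms: trifluoromethanesulfonic anhydride, O=S(=O)(OS(=O)(=O)C(F)(F)F)C(F)(F)F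
Why: Enol triflate formation under equilibrating conditions (hindered, non‑nucleophilic base) gives the linearly conjugated, thermodynamic dienyl triflate by γ‑deprotonation.

Step 10
Reactants: 14 5‑bromo‑2,4‑dichloropyridine
Product: 15 5‑bromo‑2,4‑bis[2‑(trimethylsilyl)ethoxy]pyridine
Conditions: Me3SiCH2CH2OH, NaH, DMF, 0 → 70 °C
Reagents that add atoms: 2‑(trimethylsilyl)ethanol, C[Si](C)(C)CCO
Why: Twofold SNAr: the alkoxide displaces the 4‑chloride and, on warming, the 2‑chloride while the unactivated 5‑bromide stays, installing fluoride‑labile ethers on both pyridone oxygens.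

Step 11
Reactants: 15 5‑bromo‑2,4‑bis[2‑(trimethylsilyl)ethoxy]pyridine; 13 cyclohexa‑1,3‑dien‑1‑yl trifluoromethanesulfonate
Product: 18 5‑(cyclohexa‑1,3‑dien‑1‑yl)‑2,4‑bis[2‑(trimethylsilyl)ethoxy]pyridine, via aryllithium 16 (not isolated), via arylzinc chloride 17 (not isolated)
Conditions: n‑BuLi, THF, −78 °C; ZnCl2, −78 → 0 °C; 13, Pd(PPh3)4 (5 mol %), 40 °C
Reagents that add atoms: none
Why: Bromine–lithium exchange, transmetallation to zinc and Negishi coupling (oxidative addition of the dienyl triflate to zerovalent palladium, transmetallation, reductive elimination) join the two sp2 carbons without moving the diene.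

Step 12
Reactants: 18 5‑(cyclohexa‑1,3‑dien‑1‑yl)‑2,4‑bis[2‑(trimethylsilyl)ethoxy]pyridine
Product: 19 racemic 5‑(2,3‑dioxabicyclo[2.2.2]oct‑5‑en‑1‑yl)‑2,4‑bis[2‑(trimethylsilyl)ethoxy]pyridine
Conditions: O2, tetraphenylporphyrin (1 mol %), visible light, CH2Cl2, −20 °C
Reagents that add atoms: dioxygen, O=O
Why: Key step: sensitised singlet oxygen adds suprafacially to the s‑cis diene in a [4+2] cycloaddition, so both new C–O bonds lie on one face and the cis relationship of the future 1,4‑hydroxyls is locked by the peroxide bridge (the bicycle is racemic but both enantiomers give the same achiral diol), the alkoxypyridine being inert to singlet oxygen.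

Step 13
Reactants: 19 racemic 5‑(2,3‑dioxabicyclo[2.2.2]oct‑5‑en‑1‑yl)‑2,4‑bis[2‑(trimethylsilyl)ethoxy]pyridine
Product: 21 cis‑1‑{4,6‑bis[2‑(trimethylsilyl)ethoxy]pyridin‑3‑yl}cyclohexane‑1,4‑diol, via cis‑enediol 20 (not isolated)
Conditions: H2 (1 atm), Pt/C, EtOAc, 23 °C
Reagents that add atoms: none
Why: Catalytic hydrogenation cleaves the weak O–O bond and saturates the ring alkene without breaking a C–O bond, so the cis‑1,4‑diol set in step 12 is delivered; platinum is chosen to avoid hydrogenolysis of the tertiary benzylic‑type C–O bond.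

Step 14
Reactants: 21 cis‑1‑{4,6‑bis[2‑(trimethylsilyl)ethoxy]pyridin‑3‑yl}cyclohexane‑1,4‑diol
Product: 22 5‑[cis‑1,4‑bis(triethylsilyloxy)cyclohexyl]‑2,4‑bis[2‑(trimethylsilyl)ethoxy]pyridine
Conditions: Et3SiOTf, 2,6‑lutidine, CH2Cl2, −78 → 0 °C
Reagents that add atoms: triethylsilyl trifluoromethanesulfonate, CC[Si](CC)(CC)OS(=O)(=O)C(F)(F)F
Why: Silyl triflate silylation caps both the secondary and the hindered tertiary hydroxyl before the organometallic steps.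

Step 15
Reactants: 22 5‑[cis‑1,4‑bis(triethylsilyloxy)cyclohexyl]‑2,4‑bis[2‑(trimethylsilyl)ethoxy]pyridine
Product: 24 5‑[cis‑1,4‑bis(triethylsilyloxy)cyclohexyl]‑3‑iodo‑2,4‑bis[2‑(trimethylsilyl)ethoxy]pyridine, via 3‑lithiopyridine 23 (not isolated)
Conditions: n‑BuLi, THF, −78 → −40 °C; I2, −78 °C
Reagents that add atoms: iodine, II
Why: Directed ortho‑metalation: C3–H sits between two alkoxy groups that both coordinate lithium, so deprotonation occurs only there and iodine traps the aryllithium.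

Step 16
Reactants: 24 5‑[cis‑1,4‑bis(triethylsilyloxy)cyclohexyl]‑3‑iodo‑2,4‑bis[2‑(trimethylsilyl)ethoxy]pyridine
Product: 25 5‑[cis‑1,4‑bis(triethylsilyloxy)cyclohexyl]‑3‑iodo‑2,4‑bis[2‑(trimethylsilyl)ethoxy]pyridine 1‑oxide
Conditions: mCPBA, CH2Cl2, 0 → 23 °C
Reagents that add atoms: 3‑chloroperbenzoic acid, OOC(=O)c1cccc(Cl)c1
Why: Peracid N‑oxidation of the electron‑rich pyridine nitrogen installs the future N‑hydroxyl oxygen while no oxidisable alkene is present.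

Step 17
Reactants: 25 5‑[cis‑1,4‑bis(triethylsilyloxy)cyclohexyl]‑3‑iodo‑2,4‑bis[2‑(trimethylsilyl)ethoxy]pyridine 1‑oxide; 11 (2E,4E,6E,8R,10R)‑N‑methoxy‑N,6,8,10‑tetramethyldodeca‑2,4,6‑trienamide
Product: 28 (2E,4E,6E,8R,10R)‑1‑{5‑[cis‑1,4‑bis(triethylsilyloxy)cyclohexyl]‑1‑oxido‑2,4‑bis[2‑(trimethylsilyl)ethoxy]pyridin‑1‑ium‑3‑yl}‑6,8,10‑trimethyldodeca‑2,4,6‑trien‑1‑one, via arylmagnesium chloride 26 (not isolated), via magnesium hemiaminal 27 (not isolated)
Conditions: i‑PrMgCl·LiCl, THF, −78 °C; 11, −78 → 0 °C; aq. NH4Cl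
Reagents that add atoms: none
Why: Iodine–magnesium exchange at −78 °C outpaces deprotonation next to the N‑oxide, and the arylmagnesium adds once to the Weinreb amide to give a chelated tetrahedral adduct that collapses to the ketone only on work‑up (Weinreb ketone synthesis), bringing in the intact E,E,E‑triene.

Step 18
Reactants: 28 (2E,4E,6E,8R,10R)‑1‑{5‑[cis‑1,4‑bis(triethylsilyloxy)cyclohexyl]‑1‑oxido‑2,4‑bis[2‑(trimethylsilyl)ethoxy]pyridin‑1‑ium‑3‑yl}‑6,8,10‑trimethyldodeca‑2,4,6‑trien‑1‑one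
Product: 29 militarinone A
Conditions: Bu4NF, AcOH, THF, 0 → 23 °C
Reagents that add atoms: none
Why: Fluoride‑induced desilylation cleaves both Et3Si ethers, and the two Me3SiCH2CH2 ethers fragment by β‑elimination to ethene, freeing the 4‑hydroxyl and the 2‑oxido N‑oxide, which is the N‑hydroxy‑2‑pyridone tautomer.

**Compound list**
1 | cis‑2,4‑dimethylglutaric anhydride, (3R,5S)‑3,5‑dimethyloxane‑2,6‑dione (meso) | C[C@H]1C[C@@H](C)C(=O)OC1=O | starting material
2 | meso‑(2R,4S)‑2,4‑dimethylpentane‑1,5‑diol | OC[C@@H](C)C[C@@H](C)CO | intermediate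
3 | meso‑(2R,4S)‑2,4‑dimethylpentane‑1,5‑diyl diacetate | CC(=O)OC[C@@H](C)C[C@@H](C)COC(C)=O | intermediate
4 | (2R,4S)‑5‑hydroxy‑2,4‑dimethylpentyl acetate | OC[C@@H](C)C[C@@H](C)COC(C)=O | intermediate
5 | (2R,4S)‑2,4‑dimethyl‑5‑(tosyloxy)pentyl acetate | Cc1ccc(cc1)S(=O)(=O)OC[C@@H](C)C[C@@H](C)COC(C)=O | intermediate
6 | (2R,4R)‑2,4‑dimethylhexyl acetate (formed in the flask) | CC[C@@H](C)C[C@@H](C)COC(C)=O | intermediate
7 | (2R,4R)‑2,4‑dimethylhexan‑1‑ol | CC[C@@H](C)C[C@@H](C)CO | intermediate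
8 | (2R,4R)‑2,4‑dimethylhexanal (formed in the flask) | CC[C@@H](C)C[C@@H](C)C=O | intermediate
9 | (2E,4R,6R)‑2,4,6‑trimethyloct‑2‑enal | CC[C@@H](C)C[C@@H](C)/C=C(C)/C=O | intermediate
10 | ethyl (2E,4E,6E,8R,10R)‑6,8,10‑trimethyldodeca‑2,4,6‑trienoate | CC[C@@H](C)C[C@@H](C)/C=C(C)/C=C/C=C/C(=O)OCC | intermediate
11 | (2E,4E,6E,8R,10R)‑N‑methoxy‑N,6,8,10‑tetramethyldodeca‑2,4,6‑trienamide | CC[C@@H](C)C[C@@H](C)/C=C(C)/C=C/C=C/C(=O)N(C)OC | intermediate
12 | cyclohex‑2‑en‑1‑one | O=C1C=CCCC1 | starting material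
13 | cyclohexa‑1,3‑dien‑1‑yl trifluoromethanesulfonate | FC(F)(F)S(=O)(=O)OC1=CC=CCC1 | intermediate
14 | 5‑bromo‑2,4‑dichloropyridine | Clc1cc(Cl)c(Br)cn1 | starting material
15 | 5‑bromo‑2,4‑bis[2‑(trimethylsilyl)ethoxy]pyridine | C[Si](C)(C)CCOc1cc(OCC[Si](C)(C)C)c(Br)cn1 | intermediate
16 | {4,6‑bis[2‑(trimethylsilyl)ethoxy]pyridin‑3‑yl}lithium (formed in the flask) | [Li]c1cnc(OCC[Si](C)(C)C)cc1OCC[Si](C)(C)C | intermediate
17 | {4,6‑bis[2‑(trimethylsilyl)ethoxy]pyridin‑3‑yl}zinc chloride (formed in the flask) | Cl[Zn]c1cnc(OCC[Si](C)(C)C)cc1OCC[Si](C)(C)C | intermediate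
18 | 5‑(cyclohexa‑1,3‑dien‑1‑yl)‑2,4‑bis[2‑(trimethylsilyl)ethoxy]pyridine | C[Si](C)(C)CCOc1cc(OCC[Si](C)(C)C)c(cn1)C1=CC=CCC1 | intermediate
19 | 5‑(2,3‑dioxabicyclo[2.2.2]oct‑5‑en‑1‑yl)‑2,4‑bis[2‑(trimethylsilyl)ethoxy]pyridine (racemic, one enantiomer drawn) | C[Si](C)(C)CCOc1cc(OCC[Si](C)(C)C)c(cn1)[C@]12OO[C@H](C=C1)CC2 | intermediate
20 | cis‑1‑{4,6‑bis[2‑(trimethylsilyl)ethoxy]pyridin‑3‑yl}cyclohex‑2‑ene‑1,4‑diol (racemic, one enantiomer drawn; formed in the flask) | C[Si](C)(C)CCOc1cc(OCC[Si](C)(C)C)c(cn1)[C@]1(O)C=C[C@@H](O)CC1 | intermediate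
21 | cis‑1‑{4,6‑bis[2‑(trimethylsilyl)ethoxy]pyridin‑3‑yl}cyclohexane‑1,4‑diol (hydroxyls cis, achiral) | C[Si](C)(C)CCOc1cc(OCC[Si](C)(C)C)c(cn1)[C@]1(O)CC[C@@H](O)CC1 | intermediate
22 | 5‑[cis‑1,4‑bis(triethylsilyloxy)cyclohexyl]‑2,4‑bis[2‑(trimethylsilyl)ethoxy]pyridine | C[Si](C)(C)CCOc1cc(OCC[Si](C)(C)C)c(cn1)[C@]1(O[Si](CC)(CC)CC)CC[C@@H](O[Si](CC)(CC)CC)CC1 | intermediate
23 | 3‑lithio derivative of 22 (formed in the flask) | [Li]c1c(OCC[Si](C)(C)C)ncc([C@]2(O[Si](CC)(CC)CC)CC[C@@H](O[Si](CC)(CC)CC)CC2)c1OCC[Si](C)(C)C | intermediate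
24 | 5‑[cis‑1,4‑bis(triethylsilyloxy)cyclohexyl]‑3‑iodo‑2,4‑bis[2‑(trimethylsilyl)ethoxy]pyridine | Ic1c(OCC[Si](C)(C)C)ncc([C@]2(O[Si](CC)(CC)CC)CC[C@@H](O[Si](CC)(CC)CC)CC2)c1OCC[Si](C)(C)C | intermediate
25 | 5‑[cis‑1,4‑bis(triethylsilyloxy)cyclohexyl]‑3‑iodo‑2,4‑bis[2‑(trimethylsilyl)ethoxy]pyridine 1‑oxide | Ic1c(OCC[Si](C)(C)C)[n+]([O-])cc([C@]2(O[Si](CC)(CC)CC)CC[C@@H](O[Si](CC)(CC)CC)CC2)c1OCC[Si](C)(C)C | intermediate
26 | 3‑(chloromagnesio) derivative of 25 in place of iodine (formed in the flask) | Cl[Mg]c1c(OCC[Si](C)(C)C)[n+]([O-])cc([C@]2(O[Si](CC)(CC)CC)CC[C@@H](O[Si](CC)(CC)CC)CC2)c1OCC[Si](C)(C)C | intermediate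
27 | chloromagnesium alkoxide of the N‑methoxy‑N‑methyl hemiaminal from 26 and 11 (epimers at the new carbon; formed in the flask) | CC[C@@H](C)C[C@@H](C)/C=C(C)/C=C/C=C/C(O[Mg]Cl)(N(C)OC)c1c(OCC[Si](C)(C)C)[n+]([O-])cc([C@]2(O[Si](CC)(CC)CC)CC[C@@H](O[Si](CC)(CC)CC)CC2)c1OCC[Si](C)(C)C | intermediate
28 | (2E,4E,6E,8R,10R)‑1‑{5‑[cis‑1,4‑bis(triethylsilyloxy)cyclohexyl]‑1‑oxido‑2,4‑bis[2‑(trimethylsilyl)ethoxy]pyridin‑1‑ium‑3‑yl}‑6,8,10‑trimethyldodeca‑2,4,6‑trien‑1‑one | CC[C@@H](C)C[C@@H](C)/C=C(C)/C=C/C=C/C(=O)c1c(OCC[Si](C)(C)C)[n+]([O-])cc([C@]2(O[Si](CC)(CC)CC)CC[C@@H](O[Si](CC)(CC)CC)CC2)c1OCC[Si](C)(C)C | intermediate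
29 | militarinone A | CC[C@@H](C)C[C@@H](C)/C=C(C)/C=C/C=C/C(=O)c1c(O)c([C@]2(O)CC[C@@H](O)CC2)cn(O)c1=O | target

**Totals**
Total step count: 18. Longest linear sequence: 10 steps (steps 1–8, 17, 18, from anhydride 1); the pyridine branch from 14 is 9 steps.

**Three steps most likely to fail, with fallbacks**

Step 12 (with the diene supply from step 11). Diene 18 can aromatise or isomerise, and photooxygenation may give ene or dehydrogenation products instead of the endoperoxide. The fallback leaves the cycloaddition for carbonyl addition and sets out from bromide 15. Bromine–lithium exchange (n‑BuLi, THF, −78 °C) and addition of the aryllithium to 1,4‑dioxaspiro[4.5]decan‑8‑one gives 8‑{4,6‑bis[2‑(trimethylsilyl)ethoxy]pyridin‑3‑yl}‑1,4‑dioxaspiro[4.5]decan‑8‑ol F1. Mild ketal hydrolysis (pyridinium p‑toluenesulfonate, acetone/water, 50 °C) gives 4‑{4,6‑bis[2‑(trimethylsilyl)ethoxy]pyridin‑3‑yl}‑4‑hydroxycyclohexan‑1‑one F2. NaBH4 in MeOH at −40 °C then delivers hydride axially to the conformer with the equatorial pyridyl group, giving mainly the cis‑diol, and the route is rejoined at 21.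

Step 17. The doubly ortho‑substituted arylmagnesium may add sluggishly to the Weinreb amide, or conjugate addition may compete. The fallback replaces acyl substitution by aldehyde addition and oxidation and sets out from 11 and 25. Reduction of 11 with i‑Bu2AlH (THF, −78 °C) gives (2E,4E,6E,8R,10R)‑6,8,10‑trimethyldodeca‑2,4,6‑trienal F3. Arylmagnesium 26, made from 25 as before, adds to it at −78 °C to give the bis‑allylic carbinol (2E,4E,6E,8R,10R)‑1‑{5‑[cis‑1,4‑bis(triethylsilyloxy)cyclohexyl]‑1‑oxido‑2,4‑bis[2‑(trimethylsilyl)ethoxy]pyridin‑1‑ium‑3‑yl}‑6,8,10‑trimethyldodeca‑2,4,6‑trien‑1‑ol F4 as an epimer mixture. Oxidation with MnO2 in CH2Cl2 rejoins the route at 28.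

Step 18. Basic fluoride may damage the trienone, or cleavage of the two 2‑(trimethylsilyl)ethyl ethers may stall. The fallback is a stepwise acidic unmasking that sets out from 28. HF·pyridine (THF, 0 °C) removes only the two triethylsilyl groups to give (2E,4E,6E,8R,10R)‑1‑{5‑(cis‑1,4‑dihydroxycyclohexyl)‑1‑oxido‑2,4‑bis[2‑(trimethylsilyl)ethoxy]pyridin‑1‑ium‑3‑yl}‑6,8,10‑trimethyldodeca‑2,4,6‑trien‑1‑one F5. Brief treatment with CF3CO2H in CH2Cl2 at 0 °C then cleaves the two activated ethers by acid‑induced β‑silyl fragmentation, and the route ends at 29.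

**Further compounds**
F1 | step 12 | 8‑{4,6‑bis[2‑(trimethylsilyl)ethoxy]pyridin‑3‑yl}‑1,4‑dioxaspiro[4.5]decan‑8‑ol | C[Si](C)(C)CCOc1cc(OCC[Si](C)(C)C)c(cn1)C1(O)CCC2(CC1)OCCO2
F2 | step 12 | 4‑{4,6‑bis[2‑(trimethylsilyl)ethoxy]pyridin‑3‑yl}‑4‑hydroxycyclohexan‑1‑one | C[Si](C)(C)CCOc1cc(OCC[Si](C)(C)C)c(cn1)C1(O)CCC(=O)CC1
F3 | step 17 | (2E,4E,6E,8R,10R)‑6,8,10‑trimethyldodeca‑2,4,6‑trienal | CC[C@@H](C)C[C@@H](C)/C=C(C)/C=C/C=C/C=O
F4 | step 17 | (2E,4E,6E,8R,10R)‑1‑{5‑[cis‑1,4‑bis(triethylsilyloxy)cyclohexyl]‑1‑oxido‑2,4‑bis[2‑(trimethylsilyl)ethoxy]pyridin‑1‑ium‑3‑yl}‑6,8,10‑trimethyldodeca‑2,4,6‑trien‑1‑ol (epimers at C1) | CC[C@@H](C)C[C@@H](C)/C=C(C)/C=C/C=C/C(O)c1c(OCC[Si](C)(C)C)[n+]([O-])cc([C@]2(O[Si](CC)(CC)CC)CC[C@@H](O[Si](CC)(CC)CC)CC2)c1OCC[Si](C)(C)C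
F5 | step 18 | (2E,4E,6E,8R,10R)‑1‑{5‑(cis‑1,4‑dihydroxycyclohexyl)‑1‑oxido‑2,4‑bis[2‑(trimethylsilyl)ethoxy]pyridin‑1‑ium‑3‑yl}‑6,8,10‑trimethyldodeca‑2,4,6‑trien‑1‑one | CC[C@@H](C)C[C@@H](C)/C=C(C)/C=C/C=C/C(=O)c1c(OCC[Si](C)(C)C)[n+]([O-])cc([C@]2(O)CC[C@@H](O)CC2)c1OCC[Si](C)(C)C
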